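**Strategy.** The plan rests on cutting ring B at C9–C10 and C6–C7. Because the C6 acetoxy carbon and C8 (exocyclic methylene, a latent ketone) are 1,3-related in ring B, atoms C7–C9 with the whole C11–C16 dienyl chain are one methyl ketone. This ketone can be joined to a ring A enal (C6 formyl on C5=C10) by conjugate addition at C10 followed by aldol closure of C7 onto C6. One operation thus builds ring B, the quaternary C10 and the C5, C6 and C9 centres. The precursors are the enantiopure C4-quaternary enal and the (E)-dienone, used as its internal silyl enol ether.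

Key step: step 10

Remark on numbering: atom labels C1–C20 follow labdane numbering (ring A = C1–C5 and C10; ring B = C5–C10; C4 carries the methyl and the ester, C10 the angular methyl C20, C17 is the exocyclic methylene carbon).

Assumption: with the L-valine tert-butyl ester auxiliary and a weakly coordinating additive (THF), the methylation of step 2 is taken to give the (S)-keto ester; should the sense prove opposite, hexamethylphosphoramide as additive or the D-valine ester would deliver it, and nothing else changes.

**Ring A enal**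

Step 1
Reactants: 1 methyl 2-oxocyclohexane-1-carboxylate; 2 L-valine tert-butyl ester
Product: 3 methyl 2-{[(2S)-1-tert-butoxy-3-methyl-1-oxobutan-2-yl]amino}cyclohex-1-ene-1-carboxylate
Conditions: BF3·OEt2 (cat.), benzene, reflux, Dean–Stark
Reagents that add atoms: none
Why: Condensation of a β-keto ester with a primary amine under azeotropic removal of water gives the hydrogen-bonded enamino ester (vinylogous carbamate formation), and no stereocentre is created.

Step 2
Reactants: 3 the enamino ester
Product: 6 methyl (1S)-1-methyl-2-oxocyclohexane-1-carboxylate, via lithio enamine 4 (not isolated), via methylated ketimine 5 (not isolated)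
Conditions: LiN(i-Pr)2, toluene, −78 °C; THF (2 equiv), MeI, −78 → −55 °C; then 1 M HCl (aq), rt
Reagents that add atoms: iodomethane, CI; water, O
Why: Auxiliary-controlled alkylation of a lithiated enamine, in which lithium is held by nitrogen and both ester carbonyls so that the valine isopropyl group leaves one face of the nucleophilic carbon open to iodomethane and sets the quaternary (S) centre, followed by imine hydrolysis that returns the ketone and the auxiliary.

Step 3
Reactants: 6 methyl (1S)-1-methyl-2-oxocyclohexane-1-carboxylate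
Product: 8 methyl (1S)-1,3-dimethyl-2-oxocyclohexane-1-carboxylate (both C3 epimers), via lithium enolate 7 (not isolated)
Conditions: LiN(i-Pr)2, THF, −78 °C; MeI, −78 → 0 °C
Reagents that add atoms: iodomethane, CI
Why: Kinetic enolate alkylation can only occur at the single enolisable α-carbon (ring C3, the later C10), the new centre is of no consequence because it becomes sp2 in step 4, and the quaternary centre cannot epimerise.

Step 4
Reactants: 8 methyl (1S)-1,3-dimethyl-2-oxocyclohexane-1-carboxylate
Product: 10 methyl (1S)-1,3-dimethyl-2-{[(trifluoromethyl)sulfonyl]oxy}cyclohex-2-ene-1-carboxylate, via potassium enolate 9 (not isolated)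
Conditions: KN(SiMe3)2, THF, −78 → 0 °C; PhNTf2, −78 °C → rt; aq. NH4Cl
Reagents that add atoms: N-phenylbis(trifluoromethanesulfonimide), O=S(=O)(N(c1ccccc1)S(=O)(=O)C(F)(F)F)C(F)(F)F
Why: Enol triflate formation, in which enolisation is possible only towards the methyl-bearing carbon, gives the tetrasubstituted enolate that is O-sulfonylated as is usual for 2,2,6-trisubstituted cyclohexanones, and both epimers of 8 converge.

Step 5
Reactants: 10 the enol triflate
Product: 11 methyl (1S)-2-formyl-1,3-dimethylcyclohex-2-ene-1-carboxylate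
Conditions: Pd(PPh3)4 (cat.), CO (3 atm), Bu3SnH (slow addition), LiCl, THF, 50 °C
Reagents that add atoms: carbon monoxide, [C-]#[O+]
Why: Palladium-catalysed reductive carbonylation (formylation) of an enol triflate proceeds by oxidative addition to zerovalent palladium, CO insertion and hydride transfer from tin, slow hydride addition holding back simple reduction, and the quaternary centre is not involved.

**Dienone and its enol ether**

Step 6
Reactants: 12 2-(2-bromoethyl)-2-methyl-1,3-dioxolane
Product: 13 2-(2-iodoethyl)-2-methyl-1,3-dioxolane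
Conditions: NaI, NaHCO3 (cat.), acetone, reflux
Reagents that add atoms: sodium iodide, [Na+].[I-]
Why: Finkelstein halide exchange, driven by precipitation of NaBr, provides the primary iodide needed for a fast alkylation at low temperature.

Step 7
Reactants: 14 3-methyl-2,5-dihydrothiophene 1,1-dioxide; 13 2-(2-iodoethyl)-2-methyl-1,3-dioxolane
Product: 16 3-methyl-2-[2-(2-methyl-1,3-dioxolan-2-yl)ethyl]-2,5-dihydrothiophene 1,1-dioxide (racemic), via 2-lithiosulfolene 15 (not isolated)
Conditions: LiN(SiMe3)2 added to 14 + 13, THF–HMPA, −78 °C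
Reagents that add atoms: none
Why: α-Sulfonyl carbanion alkylation with in situ trapping should occur at C2 of the sulfolene, where the allyl anion avoids placing charge on the methyl-bearing carbon, the iodide capturing the anion before it ring-opens, and the new centre is lost in step 8.

Step 8
Reactants: 16 the alkylated sulfolene
Product: 18 (5E)-6-methylocta-5,7-dien-2-one, via diene ketal 17 (not isolated)
Conditions: pyridine (cat.), toluene, reflux; then 1 M HCl, THF, rt
Reagents that add atoms: water, O
Why: Cheletropic extrusion of SO2 from a 2-substituted 3-sulfolene is disrotatory with the C2 substituent turning outwards, so the trisubstituted C12=C13 double bond should form as the (E) isomer only, and mild acetal hydrolysis then frees the ketone.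

Step 9
Reactants: 18 (5E)-6-methylocta-5,7-dien-2-one
Product: 19 trimethyl{[(5E)-6-methylocta-2,5,7-trien-2-yl]oxy}silane (enol ether double bond mainly Z)
Conditions: Me3SiCl, NaI, Et3N, MeCN, rt; pentane extraction, fractional distillation
Reagents that add atoms: chlorotrimethylsilane, C[Si](C)(C)Cl
Why: Silyl enol ether formation under equilibrating conditions (iodotrimethylsilane made in situ, amine base) favours the more substituted C8=C9 enol ether of a methyl ketone, and removal of the minor terminal isomer by distillation fixes the enolate regiochemistry of step 10 in an isolated compound.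

**Annulation and endgame**

Step 10
Reactants: 11 methyl (1S)-2-formyl-1,3-dimethylcyclohex-2-ene-1-carboxylate; 19 the silyl enol ether
Product: 23 methyl (1S,4aR,5S,8R,8aS)-8-hydroxy-1,4a-dimethyl-5-[(2E)-3-methylpenta-2,4-dien-1-yl]-6-oxodecahydronaphthalene-1-carboxylate, via aluminium-bound enal 20 (not isolated), via lithium enolate 21 (not isolated), via keto aldehyde 22 (not isolated)
Conditions: aluminium tris(2,6-diphenylphenoxide) (1.5 equiv, from Me3Al + 2,6-diphenylphenol, toluene, rt), 11, toluene, −78 °C; 21 (from 19 + MeLi, 0.95 equiv, THF, 0 °C → rt) added at −78 °C, then −40 °C; 1 M HCl quench; then LiOH·H2O, i-PrOH, 0 °C → rt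
Reagents that add atoms: none
Why: Proposed new method: the aluminium phenoxide binds the formyl oxygen of 11 (complex 20), shields C6 against 1,2-attack and activates the conjugated C10, so that the regiodefined lithium enolate 21, set free from 19 by MeLi, should add through C9 to the tetrasubstituted β-carbon C10 (Michael addition) and give keto aldehyde 22 after protonation. The closest known reaction type is the conjugate addition of lithium ketone enolates to enals complexed by aluminium tris(2,6-diphenylphenoxide) followed by aldol ring closure; it has not been shown for a β,β-disubstituted, α-branched enal that must deliver a quaternary carbon, which is why the step is a proposal. LiOH then closes ring B by a 6-(enolendo)-exo-trig aldol addition of the methyl-derived enolate carbon C7 to the C6 aldehyde. C10 is the only centre set kinetically: axial attack on the half-chair of ring A takes place syn to the pseudoaxial C4 substituent, and the flat, smaller, lithium-coordinating ester is expected in that position, so C9 should enter anti to the C4 methyl. C5, C6 and C9 are α or β to carbonyl groups and should settle by enolisation (C5 in 22, C9 in 23) and reversible aldolisation in the trans-fused chair with equatorial C6 hydroxyl and C9 chain, because an axial hydroxyl would face both axial methyl groups (on C4 and C10). The step needs 1,4- over 1,2-addition (secured by the aluminium reagent), C9 over C7 attack (secured by the isolated enol ether 19) and survival of the ketol (mild base at low temperature; an equatorial hydroxyl is poorly aligned for E1cB loss).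

Step 11
Reactants: 23 the ketol
Product: 24 methyl (1S,4aR,5S,8R,8aS)-8-(acetyloxy)-1,4a-dimethyl-5-[(2E)-3-methylpenta-2,4-dien-1-yl]-6-oxodecahydronaphthalene-1-carboxylate
Conditions: Ac2O, pyridine, DMAP (cat.), CH2Cl2, 0 °C → rt
Reagents that add atoms: acetic anhydride, CC(=O)OC(C)=O
Why: Acylation of the equatorial secondary alcohol under nucleophilic catalysis with a weak base at 0 °C should be faster than β-elimination towards the C8 ketone, and no stereocentre is touched.

Step 12
Reactants: 24 the keto acetate
Product: 25 methyl (1S,4aS,5R,8R,8aS)-8-(acetyloxy)-1,4a-dimethyl-6-methylidene-5-[(2E)-3-methylpenta-2,4-dien-1-yl]decahydronaphthalene-1-carboxylate (CNP0212193.1)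
Conditions: Zn, CH2Br2, TiCl4 (reagent pre-formed in THF), CH2Cl2, 0 °C → rt
Reagents that add atoms: dibromomethane, BrCBr
Why: Takai–Lombardo methylenation with the non-basic titanium–zinc methylene reagent should convert the hindered, enolisable C8 ketone into the exocyclic methylene without epimerising C9, eliminating the β-acetoxy group or touching either ester.

**Compound list**

1 | methyl 2-oxocyclohexane-1-carboxylate | COC(=O)C1CCCCC1=O | starting material
2 | L-valine tert-butyl ester (free base of the commercial hydrochloride) | CC(C)[C@H](N)C(=O)OC(C)(C)C | starting material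
3 | methyl 2-{[(2S)-1-tert-butoxy-3-methyl-1-oxobutan-2-yl]amino}cyclohex-1-ene-1-carboxylate | COC(=O)C1=C(N[C@@H](C(C)C)C(=O)OC(C)(C)C)CCCC1 | intermediate
4 | N-lithio derivative of 3 (chelated lithio enamine) | COC(=O)C1=C(N([Li])[C@@H](C(C)C)C(=O)OC(C)(C)C)CCCC1 | intermediate
5 | methyl (1S)-2-{[(2S)-1-tert-butoxy-3-methyl-1-oxobutan-2-yl]imino}-1-methylcyclohexane-1-carboxylate | COC(=O)[C@@]1(C)CCCCC1=N[C@@H](C(C)C)C(=O)OC(C)(C)C | intermediate
6 | methyl (1S)-1-methyl-2-oxocyclohexane-1-carboxylate | COC(=O)[C@@]1(C)CCCCC1=O | intermediate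
7 | lithium enolate of 6 (enolised towards C3) | COC(=O)[C@@]1(C)CCCC=C1O[Li] | intermediate
8 | methyl (1S)-1,3-dimethyl-2-oxocyclohexane-1-carboxylate (both C3 epimers) | COC(=O)[C@@]1(C)CCCC(C)C1=O | intermediate
9 | potassium enolate of 8 | COC(=O)[C@@]1(C)CCCC(C)=C1O[K] | intermediate
10 | methyl (1S)-1,3-dimethyl-2-{[(trifluoromethyl)sulfonyl]oxy}cyclohex-2-ene-1-carboxylate | COC(=O)[C@@]1(C)CCCC(C)=C1OS(=O)(=O)C(F)(F)F | intermediate
11 | methyl (1S)-2-formyl-1,3-dimethylcyclohex-2-ene-1-carboxylate (ring A enal) | COC(=O)[C@@]1(C)CCCC(C)=C1C=O | intermediate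
12 | 2-(2-bromoethyl)-2-methyl-1,3-dioxolane | CC1(CCBr)OCCO1 | starting material
13 | 2-(2-iodoethyl)-2-methyl-1,3-dioxolane | CC1(CCI)OCCO1 | intermediate
14 | 3-methyl-2,5-dihydrothiophene 1,1-dioxide (3-methyl-3-sulfolene) | CC1=CCS(=O)(=O)C1 | starting material
15 | 2-lithio-3-methyl-2,5-dihydrothiophene 1,1-dioxide | CC1=CCS(=O)(=O)C1[Li] | intermediate
16 | 3-methyl-2-[2-(2-methyl-1,3-dioxolan-2-yl)ethyl]-2,5-dihydrothiophene 1,1-dioxide (racemic) | CC1=CCS(=O)(=O)C1CCC1(C)OCCO1 | intermediate
17 | 2-methyl-2-[(3E)-4-methylhexa-3,5-dien-1-yl]-1,3-dioxolane | CC1(CC/C=C(\C)C=C)OCCO1 | intermediate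
18 | (5E)-6-methylocta-5,7-dien-2-one (dienone) | CC(=O)CC/C=C(\C)C=C | intermediate
19 | trimethyl{[(5E)-6-methylocta-2,5,7-trien-2-yl]oxy}silane (enol ether geometry mainly Z) | CC(O[Si](C)(C)C)=CC/C=C(\C)C=C | intermediate
20 | 1:1 complex of 11 and aluminium tris(2,6-diphenylphenoxide), aluminium on the formyl oxygen | COC(=O)[C@@]1(C)CCCC(C)=C1C=[O+][Al-](Oc1c(-c2ccccc2)cccc1-c1ccccc1)(Oc1c(-c2ccccc2)cccc1-c1ccccc1)Oc1c(-c2ccccc2)cccc1-c1ccccc1 | intermediate
21 | lithium (5E)-6-methylocta-2,5,7-trien-2-olate (C8=C9 enolate of 18) | CC(O[Li])=CC/C=C(\C)C=C | intermediate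
22 | methyl (1S,3R)-2-formyl-1,3-dimethyl-3-[(5E)-6-methyl-2-oxoocta-5,7-dien-3-yl]cyclohexane-1-carboxylate (C5 and C9 not yet settled) | COC(=O)[C@@]1(C)CCC[C@@](C)(C(C/C=C(\C)C=C)C(C)=O)C1C=O | intermediate
23 | methyl (1S,4aR,5S,8R,8aS)-8-hydroxy-1,4a-dimethyl-5-[(2E)-3-methylpenta-2,4-dien-1-yl]-6-oxodecahydronaphthalene-1-carboxylate (trans-fused ketol, equatorial hydroxyl and chain) | C=C/C(C)=C/C[C@@H]1C(=O)C[C@@H](O)[C@H]2[C@@]1(C)CCC[C@]2(C)C(=O)OC | intermediate
24 | methyl (1S,4aR,5S,8R,8aS)-8-(acetyloxy)-1,4a-dimethyl-5-[(2E)-3-methylpenta-2,4-dien-1-yl]-6-oxodecahydronaphthalene-1-carboxylate | C=C/C(C)=C/C[C@@H]1C(=O)C[C@@H](OC(C)=O)[C@H]2[C@@]1(C)CCC[C@]2(C)C(=O)OC | intermediate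
25 | methyl (1S,4aS,5R,8R,8aS)-8-(acetyloxy)-1,4a-dimethyl-6-methylidene-5-[(2E)-3-methylpenta-2,4-dien-1-yl]decahydronaphthalene-1-carboxylate | C=C/C(C)=C/C[C@@H]1C(=C)C[C@@H](OC(C)=O)[C@H]2[C@@]1(C)CCC[C@]2(C)C(=O)OC | target

**Step count.** Total: 12 steps. Longest linear sequence: 8 steps (steps 1–5, then 10, 11 and 12); the dienone branch (steps 6–9) joins at step 10.

**Steps most likely to fail**

1. Step 10 (bears the label). The enolate may act as a base and remove a γ-proton of the complexed enal (C1 or the C20 methyl) instead of adding to the crowded C10. It may also add on the face of the C4 methyl, or C5 may fail to equilibrate before ring closure. The fallback uses known chemistry and makes the C9–C10 bond by a [3,3]-sigmatropic shift instead of an intermolecular addition; it sets out from 11 and comes back to the route at 22.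
   - Luche reduction (NaBH4, CeCl3·7H2O, MeOH, 0 °C) of 11 would give methyl (1S)-2-(hydroxymethyl)-1,3-dimethylcyclohex-2-ene-1-carboxylate F1.
   - Johnson–Claisen rearrangement (triethyl orthoacetate, propionic acid cat., 140 °C), a standard route to a quaternary carbon from a cyclohexenylmethanol, would give ethyl 2-[(1S,3S)-3-(methoxycarbonyl)-1,3-dimethyl-2-methylidenecyclohexyl]acetate F2. F2 carries C9 on C10 and an exocyclic C5=C6 methylene.
   - Hydroboration–oxidation (BH3·THF, then NaBO3·4H2O) and acid-catalysed lactonisation (TsOH, toluene) would give the δ-lactone methyl (4aS,8S)-4a,8-dimethyl-3-oxooctahydro-1H-isochromene-8-carboxylate F3.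
   - Enolate alkylation at C9 (LiN(i-Pr)2, THF–DMPU, −78 °C, (E)-5-bromo-3-methylpenta-1,3-diene) would give methyl (4aR,8S)-4a,8-dimethyl-4-[(2E)-3-methylpenta-2,4-dien-1-yl]-3-oxooctahydro-1H-isochromene-8-carboxylate F4.
   - MeLi (1 equiv, THF, −78 °C) would open the lactone to methyl (1S,3R)-2-(hydroxymethyl)-1,3-dimethyl-3-[(5E)-6-methyl-2-oxoocta-5,7-dien-3-yl]cyclohexane-1-carboxylate F5.
   - Dess–Martin oxidation would then give 22, which is closed with LiOH as in step 10.
   - C5 and C9, left open in F3 to F5, are corrected by enolisation at 22 and 23.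

2. Step 5. Hydride transfer to the vinylpalladium species may outrun CO insertion at the doubly flanked carbon, so that simple reduction of the triflate competes with formylation. The fallback replaces carbonylation by cross-coupling and oxidative cleavage; it sets out from 10 and comes back at 11. Stille coupling (tributyl(vinyl)stannane, Pd(PPh3)4, LiCl, THF, reflux) would give methyl (1S)-2-ethenyl-1,3-dimethylcyclohex-2-ene-1-carboxylate F6. Lemieux–Johnson cleavage (OsO4 cat., NaIO4, 2,6-lutidine, dioxane–H2O) of the monosubstituted vinyl double bond, far more accessible than the tetrasubstituted ring double bond, would then give 11.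

3. Step 12. The Lewis acidic titanium reagent may trigger loss of acetic acid across C6–C7 from the β-acetoxy ketone, or methylenation of the ketone next to the branched C9 may stall. The fallback never exposes a β-acyloxy ketone; it sets out from 23 and comes back at 25.
   - Silylation (Et3SiOTf, 2,6-lutidine, CH2Cl2, −78 °C) would give methyl (1S,4aR,5S,8R,8aS)-1,4a-dimethyl-5-[(2E)-3-methylpenta-2,4-dien-1-yl]-6-oxo-8-[(triethylsilyl)oxy]decahydronaphthalene-1-carboxylate F7.
   - Wittig methylenation (Ph3PCH3Br, KOt-Bu, toluene, rt → 60 °C) would give methyl (1S,4aS,5R,8R,8aS)-1,4a-dimethyl-6-methylidene-5-[(2E)-3-methylpenta-2,4-dien-1-yl]-8-[(triethylsilyl)oxy]decahydronaphthalene-1-carboxylate F8.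
   - Desilylation (HF·pyridine, THF, 0 °C) would give methyl (1S,4aS,5R,8R,8aS)-8-hydroxy-1,4a-dimethyl-6-methylidene-5-[(2E)-3-methylpenta-2,4-dien-1-yl]decahydronaphthalene-1-carboxylate F9.
   - Acetylation (Ac2O, pyridine, DMAP cat.) of this homoallylic alcohol, which can no longer eliminate, would give 25.

Further compounds
F1 | step 10 | methyl (1S)-2-(hydroxymethyl)-1,3-dimethylcyclohex-2-ene-1-carboxylate | COC(=O)[C@@]1(C)CCCC(C)=C1CO
F2 | step 10 | ethyl 2-[(1S,3S)-3-(methoxycarbonyl)-1,3-dimethyl-2-methylidenecyclohexyl]acetate | COC(=O)[C@@]1(C)CCC[C@@](C)(CC(=O)OCC)C1=C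
F3 | step 10 | methyl (4aS,8S)-4a,8-dimethyl-3-oxooctahydro-1H-isochromene-8-carboxylate (C8a open) | COC(=O)[C@@]1(C)CCC[C@@]2(C)CC(=O)OCC12
F4 | step 10 | methyl (4aR,8S)-4a,8-dimethyl-4-[(2E)-3-methylpenta-2,4-dien-1-yl]-3-oxooctahydro-1H-isochromene-8-carboxylate (C4 and C8a open) | COC(=O)[C@@]1(C)CCC[C@@]2(C)C(C/C=C(\C)C=C)C(=O)OCC12
F5 | step 10 | methyl (1S,3R)-2-(hydroxymethyl)-1,3-dimethyl-3-[(5E)-6-methyl-2-oxoocta-5,7-dien-3-yl]cyclohexane-1-carboxylate | COC(=O)[C@@]1(C)CCC[C@@](C)(C(C/C=C(\C)C=C)C(C)=O)C1CO
F6 | step 5 | methyl (1S)-2-ethenyl-1,3-dimethylcyclohex-2-ene-1-carboxylate | COC(=O)[C@@]1(C)CCCC(C)=C1C=C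
F7 | step 12 | methyl (1S,4aR,5S,8R,8aS)-1,4a-dimethyl-5-[(2E)-3-methylpenta-2,4-dien-1-yl]-6-oxo-8-[(triethylsilyl)oxy]decahydronaphthalene-1-carboxylate | C=C/C(C)=C/C[C@@H]1C(=O)C[C@@H](O[Si](CC)(CC)CC)[C@H]2[C@@]1(C)CCC[C@]2(C)C(=O)OC
F8 | step 12 | methyl (1S,4aS,5R,8R,8aS)-1,4a-dimethyl-6-methylidene-5-[(2E)-3-methylpenta-2,4-dien-1-yl]-8-[(triethylsilyl)oxy]decahydronaphthalene-1-carboxylate | C=C/C(C)=C/C[C@@H]1C(=C)C[C@@H](O[Si](CC)(CC)CC)[C@H]2[C@@]1(C)CCC[C@]2(C)C(=O)OC
F9 | step 12 | methyl (1S,4aS,5R,8R,8aS)-8-hydroxy-1,4a-dimethyl-6-methylidene-5-[(2E)-3-methylpenta-2,4-dien-1-yl]decahydronaphthalene-1-carboxylate | C=C/C(C)=C/C[C@@H]1C(=C)C[C@@H](O)[C@H]2[C@@]1(C)CCC[C@]2(C)C(=O)OC
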